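Everything rests on cutting ring A at C5'–C6' and C1'–C2'. The step exploits how ring A is substituted. The acyl-bearing carbon C1' and its oxygenated neighbour C6' can be read as the C=C of a vinylogous ester. The run C2'(O)–C3'(CH3)–C4'(O)–C5'(CH2–ring B) is the enolised backbone of a 2-methyl-3-oxo ester. One polarised [4+2] addition, then loss of HBr and methanol, should deliver the hexasubstituted arene with three differentiated oxygens. The diene already carries chromanone ring B as its 5,7-dibenzyl ether, with the C4 ketone deliberately masked as a third silyl enol ether. Its partner is a (Z)-α-bromo-β-benzyloxy enone.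

Key step: step 10

Remarks
- Numbering: ring A is primed (C1' isobutyryl, C2' OH, C3' CH3, C4' OCH3, C5' CH2, C6' OH). Ring B uses chromanone numbers.
- Stereochemistry: the target has no stereocentre. Compounds 11, 13, 15, 18, 20 and 21 are racemic and their stereocentres are erased later.
- Assumption: 11 and 15 are taken as catalogue compounds.
- Ring B ketone: it is enolisable and cannot be expected to stay untouched under conditions that turn a β-keto ester into its bis-silyl diene. It is therefore silylated on purpose (14) and comes back in the acidic stage of step 10.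
- Order of events in step 10: base comes before acid. HBr is removed while ring A still has no ring carbonyl, so benzyl alcohol cannot be expelled.
- Side chain: it is grown from the aldehyde under weakly acidic or neutral conditions. No 2,4,6-trioxygenated benzylic halide and no dianion is needed next to the enolisable ketone.

Step 1
Reactants: 1 2-methylphloroglucinol; 2 3,3-dimethylacrylic acid
Product: 3 5,7-dihydroxy-2,2,6-trimethylchroman-4-one
Conditions: P2O5, MeSO3H, 70 °C
Reagents that add atoms: none
Why: Friedel–Crafts acylation at one of the two equivalent free ring carbons and acid-mediated oxa-Michael closure build the chromanone, and closure should run through the unhindered oxygen para to the methyl group because the methyl-flanked hydroxyl is held in the chelate to the new carbonyl, a preference reinforced by the acid-reversible (Wessely–Moser-type) ring opening, with any 8-methyl isomer removed by chromatography.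

Step 2
Reactants: 3 5,7-dihydroxy-2,2,6-trimethylchroman-4-one
Product: 5 5,7-dihydroxy-2,2,6-trimethyl-4-oxochromane-8-carbaldehyde, via iminium chloride 4 (not isolated)
Conditions: POCl3 (1.2 equiv), DMF, EtOAc, 0 °C → rt; then H2O, 50 °C
Reagents that add atoms: N,N-dimethylformamide CN(C)C=O; water O
Why: Vilsmeier–Haack formylation can only strike C8, the single unsubstituted and strongly activated aromatic position, and with a small excess of reagent at or below room temperature the chelated, hindered C4 ketone should escape chloroformylation.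

Step 3
Reactants: 5 5,7-dihydroxy-2,2,6-trimethyl-4-oxochromane-8-carbaldehyde
Product: 6 5,7-bis(benzyloxy)-2,2,6-trimethyl-4-oxochromane-8-carbaldehyde
Conditions: BnBr (2.5 equiv), K2CO3, DMF, 60 °C
Reagents that add atoms: benzyl bromide BrCc1ccccc1
Why: Williamson etherification in a warm dipolar aprotic solvent overcomes the hydrogen bonds of both chelated phenols, and benzyl is chosen because all benzyl groups of the route leave together in the last step.

Step 4
Reactants: 6 5,7-bis(benzyloxy)-2,2,6-trimethyl-4-oxochromane-8-carbaldehyde; 7 Meldrum's acid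
Product: 10 3-[5,7-bis(benzyloxy)-2,2,6-trimethyl-4-oxochroman-8-yl]propanoic acid, via arylidene dioxanedione 8 (not isolated), via arylmethyl dioxanedione 9 (not isolated)
Conditions: HCO2H–Et3N (5:2), 95 °C
Reagents that add atoms: none
Why: In this one-pot reductive Knoevenagel sequence condensation gives 8, formate delivers hydride to its β-carbon to give 9, and the water released in the condensation opens the dioxanedione, which loses acetone and CO2, so the two-carbon acid chain is added without a benzylic halide or a strong base.

Step 5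
Reactants: 10 3-[5,7-bis(benzyloxy)-2,2,6-trimethyl-4-oxochroman-8-yl]propanoic acid; 11 3-methoxy-2-methyl-3-oxopropanoic acid
Product: 13 methyl 5-[5,7-bis(benzyloxy)-2,2,6-trimethyl-4-oxochroman-8-yl]-2-methyl-3-oxopentanoate, via acyl imidazolide 12 (not isolated)
Conditions: CDI, THF, rt; then 11, MgCl2, Et3N, MeCN, rt → 40 °C; aq HCl work-up
Reagents that add atoms: none
Why: In the Masamune–Brooks homologation the acyl imidazolide C-acylates the magnesium enolate of the malonate half ester and decarboxylation follows under near-neutral conditions that spare benzyl ethers and chromanone, and the new C2 stereocentre is racemic, labile and destroyed in step 6.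

Step 6
Reactants: 13 methyl 5-[5,7-bis(benzyloxy)-2,2,6-trimethyl-4-oxochroman-8-yl]-2-methyl-3-oxopentanoate
Product: 14 5,7-bis(benzyloxy)-8-[(2Z,4Z)-5-methoxy-4-methyl-3,5-bis(trimethylsilyloxy)penta-2,4-dien-1-yl]-2,2,6-trimethyl-4-(trimethylsilyloxy)-2H-chromene
Conditions: TMSOTf (3.6 equiv), Et3N (4.5 equiv), Et2O, 0 °C → rt; pentane extraction, used crude
Reagents that add atoms: trimethylsilyl triflate C[Si](C)(C)OS(=O)(=O)C(F)(F)F
Why: Soft enolisation with TMSOTf and Et3N is the established one-flask route from β-keto esters to 1-alkoxy-1,3-bis(silyloxy)dienes, and because it also silylates the aryl alkyl ketone of ring B an excess is used so that one uniform tris-silyl compound results, whose neopentyl-flanked aryl enol ether is far less nucleophilic than the ketene-acetal diene (only the 2Z geometry, with CH2–ring B outside the s-cis diene, matters).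

Step 7
Reactants: 15 4-methylpent-1-yn-3-ol
Product: 16 4-methylpent-1-yn-3-one
Conditions: IBX, EtOAc, 75 °C
Reagents that add atoms: none
Why: IBX oxidation of a secondary propargylic alcohol to the ynone is routine and removes the only stereocentre of 15.

Step 8
Reactants: 16 4-methylpent-1-yn-3-one
Product: 17 (E)-1-(benzyloxy)-4-methylpent-1-en-3-one
Conditions: BnOH, DABCO (10 mol %), CH2Cl2, 0 °C → rt
Reagents that add atoms: benzyl alcohol OCc1ccccc1
Why: DABCO-catalysed oxa-Michael addition of an alcohol to a terminal ynone forms only the O–C bond and gives the thermodynamically preferred E β-alkoxy enone, which avoids the O- versus C-alkylation problem of a formyl ketone enolate.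

Step 9
Reactants: 17 (E)-1-(benzyloxy)-4-methylpent-1-en-3-one
Product: 19 (Z)-1-(benzyloxy)-2-bromo-4-methylpent-1-en-3-one, via dibromide 18 (not isolated)
Conditions: Br2, CH2Cl2, −78 °C; then Et3N, −78 °C → rt
Reagents that add atoms: bromine BrBr
Why: Bromine addition to the enol-ether double bond and amine-induced loss of the acidic α-proton together with the bromide on the ether carbon (bromination–dehydrobromination of a vinylogous ester) should give the Z isomer, in which acyl group and OBn stay trans.

Step 10
Reactants: 14 tris-silyl diene; 19 (Z)-1-(benzyloxy)-2-bromo-4-methylpent-1-en-3-one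
Product: 22 8-{[2-(benzyloxy)-4,6-dihydroxy-5-methyl-3-(2-methylpropanoyl)phenyl]methyl}-5,7-bis(benzyloxy)-2,2,6-trimethylchroman-4-one, via bromo cycloadduct 20 (not isolated), via cyclohexadiene ketal 21 (not isolated)
Conditions: 19 (1.5 equiv), toluene (1 M), 80 °C; then DBU (2 equiv), 0 °C; then 1 M HCl, THF, rt
Reagents that add atoms: none
Why: Proposed new method: the nucleophilic diene terminus (future C5') bonds to the β-carbon of the push–pull bromo enone (C6') and the ketene-acetal carbon (C2') closes onto the α-carbon (C1') in a strongly asynchronous but suprafacial intermolecular [4+2] addition, which closes ring A as a six-membered carbocycle (20) by forming both bonds between the two components. The closest known reaction type is the Diels–Alder aromatisation of 1-alkoxy-1,3-bis(silyloxy)dienes with haloquinones and cyclic α-halo enones, in which the halogen likewise supplies the oxidation level; an acyclic β-alkoxy α-bromo enone has not been used in this role. Orientation is secured by matched polarity (largest donor coefficient at the diene carbon remote from the ketene acetal, largest acceptor coefficient at the enone β-carbon), and the C3' methyl group closes off the competing [3+3] mode through the central diene carbon because that path cannot aromatise. The selectivity that decides the step is loss of HBr and not of benzyl alcohol: the Z dienophile places Br (C1') and H (C6') trans in 20 so that they can become antiperiplanar, and as long as C2' is a ketal and C4' a silyl enol ether no ring carbonyl acidifies H–C5', so DBU has an E2 dehydrobromination to the push–pull alkene 21 open to it but no enolate from which benzyloxide could be expelled. Acid is admitted only afterwards, when OBn sits on an sp2 carbon: the mixed ketal at C2' then loses methanol, the dienone tautomerises at C5' to the phenol, and the three silyl groups are hydrolysed, which frees C2'–OH and C4'–OH and returns the C4 ketone of ring B; Lewis acids are left out throughout because the C2' and C4' oxygens would assist ionisation of the C6'–OBn bond. No stereocentre survives, so apart from the cis addition no stereocontrol is needed.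

Step 11
Reactants: 22 4'-O-demethylmallopallidol 6',5,7-tribenzyl ether
Product: 23 8-{[2-(benzyloxy)-4-hydroxy-6-methoxy-5-methyl-3-(2-methylpropanoyl)phenyl]methyl}-5,7-bis(benzyloxy)-2,2,6-trimethylchroman-4-one
Conditions: MeI (1.2 equiv), K2CO3, acetone, 40 °C
Reagents that add atoms: iodomethane CI
Why: Williamson methylation with a mild carbonate base discriminates between the free, more acidic C4' phenol para to the acyl group and the C2' phenol locked in a hydrogen bond to the isobutyryl carbonyl.

Step 12
Reactants: 23 mallopallidol 6',5,7-tribenzyl ether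
Product: 24 mallopallidol
Conditions: H2 (1 atm), 10% Pd/C, EtOAc–MeOH, rt
Reagents that add atoms: none
Why: Catalytic hydrogenolysis cleaves the three aryl benzyl ethers under conditions that leave the electron-rich chelated aryl ketones, the aryl methyl ether and the diarylmethane bridge intact.

Compound list
1 | 2-methylphloroglucinol (2-methylbenzene-1,3,5-triol) | Cc1c(O)cc(O)cc1O | starting material
2 | 3,3-dimethylacrylic acid (3-methylbut-2-enoic acid) | CC(C)=CC(=O)O | starting material
3 | 5,7-dihydroxy-2,2,6-trimethylchroman-4-one | O=C1CC(C)(C)Oc2cc(O)c(C)c(O)c12 | intermediate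
4 | (5,7-dihydroxy-2,2,6-trimethyl-4-oxochroman-8-yl)methylidene(dimethyl)iminium chloride | C[N+](C)=Cc1c(O)c(C)c(O)c2c1OC(C)(C)CC2=O.[Cl-] | intermediate
5 | 5,7-dihydroxy-2,2,6-trimethyl-4-oxochromane-8-carbaldehyde | O=Cc1c(O)c(C)c(O)c2c1OC(C)(C)CC2=O | intermediate
6 | 5,7-bis(benzyloxy)-2,2,6-trimethyl-4-oxochromane-8-carbaldehyde | O=Cc1c(OCc2ccccc2)c(C)c(OCc2ccccc2)c2c1OC(C)(C)CC2=O | intermediate
7 | Meldrum's acid (2,2-dimethyl-1,3-dioxane-4,6-dione) | CC1(C)OC(=O)CC(=O)O1 | starting material
8 | 5-{[5,7-bis(benzyloxy)-2,2,6-trimethyl-4-oxochroman-8-yl]methylidene}-2,2-dimethyl-1,3-dioxane-4,6-dione | CC1(C)OC(=O)C(=Cc2c(OCc3ccccc3)c(C)c(OCc3ccccc3)c3c2OC(C)(C)CC3=O)C(=O)O1 | intermediate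
9 | 5-{[5,7-bis(benzyloxy)-2,2,6-trimethyl-4-oxochroman-8-yl]methyl}-2,2-dimethyl-1,3-dioxane-4,6-dione | CC1(C)OC(=O)C(Cc2c(OCc3ccccc3)c(C)c(OCc3ccccc3)c3c2OC(C)(C)CC3=O)C(=O)O1 | intermediate
10 | 3-[5,7-bis(benzyloxy)-2,2,6-trimethyl-4-oxochroman-8-yl]propanoic acid | OC(=O)CCc1c(OCc2ccccc2)c(C)c(OCc2ccccc2)c2c1OC(C)(C)CC2=O | intermediate
11 | 3-methoxy-2-methyl-3-oxopropanoic acid (monomethyl methylmalonate, racemic) | COC(=O)C(C)C(=O)O | starting material
12 | 1-{3-[5,7-bis(benzyloxy)-2,2,6-trimethyl-4-oxochroman-8-yl]propanoyl}imidazole | O=C(CCc1c(OCc2ccccc2)c(C)c(OCc2ccccc2)c2c1OC(C)(C)CC2=O)n1ccnc1 | intermediate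
13 | methyl 5-[5,7-bis(benzyloxy)-2,2,6-trimethyl-4-oxochroman-8-yl]-2-methyl-3-oxopentanoate (racemic, C2 labile) | COC(=O)C(C)C(=O)CCc1c(OCc2ccccc2)c(C)c(OCc2ccccc2)c2c1OC(C)(C)CC2=O | intermediate
14 | 5,7-bis(benzyloxy)-8-[(2Z,4Z)-5-methoxy-4-methyl-3,5-bis(trimethylsilyloxy)penta-2,4-dien-1-yl]-2,2,6-trimethyl-4-(trimethylsilyloxy)-2H-chromene | CO/C(O[Si](C)(C)C)=C(\C)/C(O[Si](C)(C)C)=C/Cc1c(OCc2ccccc2)c(C)c(OCc2ccccc2)c2c1OC(C)(C)C=C2O[Si](C)(C)C | intermediate
15 | 4-methylpent-1-yn-3-ol (racemic) | CC(C)C(O)C#C | starting material
16 | 4-methylpent-1-yn-3-one | CC(C)C(=O)C#C | intermediate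
17 | (E)-1-(benzyloxy)-4-methylpent-1-en-3-one | CC(C)C(=O)/C=C/OCc1ccccc1 | intermediate
18 | 1-(benzyloxy)-1,2-dibromo-4-methylpentan-3-one (racemic, diastereomer mixture) | CC(C)C(=O)C(Br)C(Br)OCc1ccccc1 | intermediate
19 | (Z)-1-(benzyloxy)-2-bromo-4-methylpent-1-en-3-one | CC(C)C(=O)/C(Br)=C/OCc1ccccc1 | intermediate
20 | bromo cycloadduct: cyclohex-3-ene with Br and isobutyryl at C1', OMe and OTMS at C2', CH3 at C3', OTMS at C4', CH2–ring B (4-silyloxychromene form) at C5', OBn at C6'; Br and OBn cis; racemic; epimers at C2' and C5' | CC(C)C(=O)[C@]1(Br)[C@@H](OCc2ccccc2)C(Cc2c(OCc3ccccc3)c(C)c(OCc3ccccc3)c3c2OC(C)(C)C=C3O[Si](C)(C)C)C(O[Si](C)(C)C)=C(C)C1(OC)O[Si](C)(C)C | intermediate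
21 | cyclohexa-1,4-diene ketal: C1'(isobutyryl)=C6'(OBn), C3'(CH3)=C4'(OTMS), C2'(OMe)(OTMS), C5'H–CH2–ring B (4-silyloxychromene form); racemic, epimers | CC(C)C(=O)C1=C(OCc2ccccc2)C(Cc2c(OCc3ccccc3)c(C)c(OCc3ccccc3)c3c2OC(C)(C)C=C3O[Si](C)(C)C)C(O[Si](C)(C)C)=C(C)C1(OC)O[Si](C)(C)C | intermediate
22 | 4'-O-demethylmallopallidol 6',5,7-tribenzyl ether | Cc1c(O)c(C(=O)C(C)C)c(OCc2ccccc2)c(Cc2c(OCc3ccccc3)c(C)c(OCc3ccccc3)c3c2OC(C)(C)CC3=O)c1O | intermediate
23 | mallopallidol 6',5,7-tribenzyl ether | COc1c(C)c(O)c(C(=O)C(C)C)c(OCc2ccccc2)c1Cc1c(OCc2ccccc2)c(C)c(OCc2ccccc2)c2c1OC(C)(C)CC2=O | intermediate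
24 | mallopallidol | COc1c(C)c(O)c(C(=O)C(C)C)c(O)c1Cc1c(O)c(C)c(O)c2c1OC(C)(C)CC2=O | target

Total step count: 12. Longest linear sequence: 9 (steps 1–6, then 10–12). Steps 7–9 form the convergent branch.

Steps most likely to fail

Step 10. Several processes could defeat this step.
- The addition may stall, because the closing C1'–C2' bond joins two fully substituted carbons.
- A first-formed zwitterion may collapse by silyl transfer and expulsion of benzyloxide, or close through the enone oxygen in a hetero-Diels–Alder sense.
- DBU may attack bromine instead of H–C6'.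
- DBU may trigger a Favorskii-type contraction through the isopropyl α'-proton.
- DBU may aromatise 21 before the acid stage with departure of silanolate in place of methanol.

The fallback gives up ring construction and joins two finished rings through the methylene bridge. This is the known o-quinone methide chemistry of phenolic Mannich bases with acylphloroglucinols. It sets out from 1 and 3 and comes back at 24. Friedel–Crafts acylation of 1 with isobutyryl chloride and AlCl3 should give 2-methyl-1-(2,4,6-trihydroxy-3-methylphenyl)propan-1-one F1. One equivalent of Me2SO4 with K2CO3 in acetone should methylate its non-chelated para hydroxyl to give 1-(2,6-dihydroxy-4-methoxy-3-methylphenyl)-2-methylpropan-1-one F2. A Mannich reaction of 3 with dimethylmethylideneammonium iodide at its only free position should give 8-[(dimethylamino)methyl]-5,7-dihydroxy-2,2,6-trimethylchroman-4-one F3. Heating F3 with F2 in dioxane should release the ring B o-quinone methide F4. The single free carbon of F2 then traps it to give 24 directly.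

Step 6. Silylation may stop short on the ester arm or leave the ring B ketone only partly masked. The labile O–Si bonds may also hydrolyse while the unpurifiable diene is handled.

The fallback installs the future C4' methyl ether before the diene is made. It sets out from 13, comes back at 23 and makes step 11 unnecessary. Acid-catalysed enol etherification of 13 with HC(OMe)3 (cat. H2SO4, MeOH) should give the stable, chromatographable methyl (E)-5-[5,7-bis(benzyloxy)-2,2,6-trimethyl-4-oxochroman-8-yl]-3-methoxy-2-methylpent-2-enoate F5. Kinetic deprotonation with LDA (2.2 equiv) and TMSCl in THF at −78 °C should silylate the ester dienolate and the chromanone enolate irreversibly. This gives the 1,3-dimethoxy-1-silyloxy diene F6. Under the conditions of step 10 with 19, F6 should pass through the methoxy bromo cycloadduct F7 and the methoxy cyclohexadiene ketal F8 to 23.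

Step 4. Hydride transfer from formate to the strongly donor-substituted, doubly ortho-substituted arylidene 8 may be too slow. The sequence would then halt at 8 or revert by retro-Knoevenagel cleavage.

The fallback replaces steps 4 and 5 by γ-alkylation of a β-keto ester dianion. It sets out from 6 and comes back at 13. NaBH4 in MeOH–THF at 0 °C should reduce only the aldehyde, giving 5,7-bis(benzyloxy)-8-(hydroxymethyl)-2,2,6-trimethylchroman-4-one F9. PBr3 in Et2O at 0 °C should give 5,7-bis(benzyloxy)-8-(bromomethyl)-2,2,6-trimethylchroman-4-one F10, which is used at once. F10 is added at −78 °C to the dianion of methyl 2-methyl-3-oxobutanoate (LDA, 2.1 equiv, THF), whose terminal carbon should be alkylated to give 13.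

Further compounds
F1 | step 10 | 2-methyl-1-(2,4,6-trihydroxy-3-methylphenyl)propan-1-one | CC(C)C(=O)c1c(O)cc(O)c(C)c1O
F2 | step 10 | 1-(2,6-dihydroxy-4-methoxy-3-methylphenyl)-2-methylpropan-1-one | CC(C)C(=O)c1c(O)cc(OC)c(C)c1O
F3 | step 10 | 8-[(dimethylamino)methyl]-5,7-dihydroxy-2,2,6-trimethylchroman-4-one | CN(C)Cc1c(O)c(C)c(O)c2c1OC(C)(C)CC2=O
F4 | step 10 | ring B o-quinone methide (5-hydroxy-2,2,6-trimethyl-8-methylidene-2,3-dihydrochromene-4,7-dione) | C=C1C(=O)C(C)=C(O)C2=C1OC(C)(C)CC2=O
F5 | step 6 | methyl (E)-5-[5,7-bis(benzyloxy)-2,2,6-trimethyl-4-oxochroman-8-yl]-3-methoxy-2-methylpent-2-enoate | COC(=O)/C(C)=C(/OC)CCc1c(OCc2ccccc2)c(C)c(OCc2ccccc2)c2c1OC(C)(C)CC2=O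
F6 | step 6 | 5,7-bis(benzyloxy)-8-[(2Z,4Z)-3,5-dimethoxy-4-methyl-5-(trimethylsilyloxy)penta-2,4-dien-1-yl]-2,2,6-trimethyl-4-(trimethylsilyloxy)-2H-chromene | CO/C(O[Si](C)(C)C)=C(\C)/C(OC)=C/Cc1c(OCc2ccccc2)c(C)c(OCc2ccccc2)c2c1OC(C)(C)C=C2O[Si](C)(C)C
F7 | step 6 | methoxy bromo cycloadduct (as 20 but OMe at C4'; Br and OBn cis; racemic) | CC(C)C(=O)[C@]1(Br)[C@@H](OCc2ccccc2)C(Cc2c(OCc3ccccc3)c(C)c(OCc3ccccc3)c3c2OC(C)(C)C=C3O[Si](C)(C)C)C(OC)=C(C)C1(OC)O[Si](C)(C)C
F8 | step 6 | methoxy cyclohexadiene ketal (as 21 but OMe at C4'; racemic) | CC(C)C(=O)C1=C(OCc2ccccc2)C(Cc2c(OCc3ccccc3)c(C)c(OCc3ccccc3)c3c2OC(C)(C)C=C3O[Si](C)(C)C)C(OC)=C(C)C1(OC)O[Si](C)(C)C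
F9 | step 4 | 5,7-bis(benzyloxy)-8-(hydroxymethyl)-2,2,6-trimethylchroman-4-one | OCc1c(OCc2ccccc2)c(C)c(OCc2ccccc2)c2c1OC(C)(C)CC2=O
F10 | step 4 | 5,7-bis(benzyloxy)-8-(bromomethyl)-2,2,6-trimethylchroman-4-one | BrCc1c(OCc2ccccc2)c(C)c(OCc2ccccc2)c2c1OC(C)(C)CC2=O
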